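**Plan**
- Retrosynthesis: the three benzyl ethers come off last. Ring C is stepped down from the flavonol level (C2=C3–OH, C4=O) through the 3,4-dione and the 3,4-diol to a flav-3-ene, which is cut at O1–C2 and C3–C4.
- Enabling feature: C4 sits on C4a of ring A, directly ortho to C8a, the carbon that bears O1, and C2–C3 is a two-carbon bridge with ring B on C2. Ring A therefore maps onto a salicylaldehyde (CHO = C4, ortho OH = O1, next to the C8 methoxy), and C3–C2–ring B maps onto an (E)-styrylboronic acid.
- Forward, fragments: rings A and B are bought as benzaldehydes. Ring A is re-patterned (CHO to OMe through Baeyer–Villiger oxidation, then a new CHO ortho to the freed phenol). Ring B is homologated to the alkyne and hydroborated.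
- Forward, union: the two fragments are joined and ring C, the only ring built, closes in the same operation. Dihydroxylation, double oxidation and hydrogenolysis finish the flavonol.
- Stereochemistry: the target is achiral. C2 arises racemic, C3 and C4 follow from syn dihydroxylation anti to the C2 aryl group, and all three centres vanish on oxidation. Only the E geometry of the boronic acid, set by syn hydroboration, has to be made.

Key step: step 10

Assumption: all chiral intermediates are racemic. Each SMILES shows one enantiomer, and the drawn series is spatially consistent from one compound to the next.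

**Route**

Step 1
Reactants: 1 2,4,6-trihydroxybenzaldehyde
Product: 2 2,4-bis(benzyloxy)-6-hydroxybenzaldehyde
Conditions: BnBr (2.05 equiv), K2CO3 (2.2 equiv), DMF, 0 °C to rt
Reagents that add atoms: benzyl bromide, BrCc1ccccc1
Why: Williamson etherification with a limiting amount of halide should take the acidic para hydroxyl and one ortho hydroxyl, while the remaining ortho hydroxyl is tied up in a strong hydrogen bond to the aldehyde and is alkylated much more slowly.

Step 2
Reactants: 2 2,4-bis(benzyloxy)-6-hydroxybenzaldehyde
Product: 3 2,4-bis(benzyloxy)-6-(methoxymethoxy)benzaldehyde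
Conditions: NaH, MOMCl, THF/DMF, 0 °C to rt
Reagents that add atoms: chloromethyl methyl ether, COCCl
Why: Irreversible deprotonation with NaH breaks the hydrogen-bonded chelate and the phenoxide is O-alkylated by the reactive chloromethyl ether (Williamson-type acetal protection), which gives a mask that is orthogonal to the benzyl ethers and stable to peracid and base.

Step 3
Reactants: 3 2,4-bis(benzyloxy)-6-(methoxymethoxy)benzaldehyde
Product: 5 2,4-bis(benzyloxy)-6-(methoxymethoxy)phenol, via aryl formate 4 (not isolated)
Conditions: mCPBA, CH2Cl2, 0 °C to rt; then K2CO3 (cat.), MeOH, rt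
Reagents that add atoms: 3-chloroperoxybenzoic acid (mCPBA), O=C(OO)c1cccc(Cl)c1
Why: Baeyer–Villiger oxidation (Dakin-type outcome): in the Criegee adduct the very electron-rich aryl group migrates in preference to hydride, and mild methanolysis of formate 4 frees the phenol without touching the MOM or benzyl ethers.

Step 4
Reactants: 5 2,4-bis(benzyloxy)-6-(methoxymethoxy)phenol
Product: 6 1,5-bis(benzyloxy)-2-methoxy-3-(methoxymethoxy)benzene
Conditions: MeI, K2CO3, acetone, reflux
Reagents that add atoms: iodomethane, CI
Why: Williamson methylation of the only free phenol fixes the future C8 methoxy group unambiguously between the MOM ether and a benzyl ether.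

Step 5
Reactants: 6 1,5-bis(benzyloxy)-2-methoxy-3-(methoxymethoxy)benzene
Product: 7 3,5-bis(benzyloxy)-2-methoxyphenol
Conditions: HCl (cat.), MeOH/THF, 50 °C
Reagents that add atoms: none
Why: Acid-catalysed acetal exchange with methanol removes the MOM group, whereas aryl benzyl and methyl ethers are inert to dilute HCl.

Step 6
Reactants: 7 3,5-bis(benzyloxy)-2-methoxyphenol
Product: 8 4,6-bis(benzyloxy)-2-hydroxy-3-methoxybenzaldehyde
Conditions: MgCl2, Et3N, (CH2O)n, MeCN, reflux; aq HCl work-up
Reagents that add atoms: paraformaldehyde (reacts as formaldehyde), C=O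
Why: Casnati–Skattebøl ortho-formylation: magnesium-templated delivery of formaldehyde is specific for the position ortho to the phenol, only one such position is free in 7, and hydride transfer to a second formaldehyde raises the hydroxymethyl stage to the aldehyde.

Step 7
Reactants: 9 3-hydroxy-4,5-dimethoxybenzaldehyde
Product: 10 3-(benzyloxy)-4,5-dimethoxybenzaldehyde
Conditions: BnBr, K2CO3, DMF, rt
Reagents that add atoms: benzyl bromide, BrCc1ccccc1
Why: Williamson benzylation of the single phenol should proceed cleanly since the non-enolisable aldehyde is inert to K2CO3.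

Step 8
Reactants: 10 3-(benzyloxy)-4,5-dimethoxybenzaldehyde
Product: 11 1-(benzyloxy)-5-ethynyl-2,3-dimethoxybenzene
Conditions: Ohira–Bestmann reagent, K2CO3, MeOH, rt
Reagents that add atoms: dimethyl (1-diazo-2-oxopropyl)phosphonate, COP(=O)(OC)C(=[N+]=[N-])C(C)=O
Why: Seyferth–Gilbert homologation in the Ohira–Bestmann variant: methanolysis frees the diazomethylphosphonate anion, which adds to the aldehyde, loses dimethyl phosphate and N2, and gives the terminal alkyne by 1,2-hydride shift under conditions mild enough for all three ethers.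

Step 9
Reactants: 11 1-(benzyloxy)-5-ethynyl-2,3-dimethoxybenzene; 12 catecholborane
Product: 14 [(E)-2-[3-(benzyloxy)-4,5-dimethoxyphenyl]ethenyl]boronic acid, via catechol boronate 13 (not isolated)
Conditions: catecholborane (1.2 equiv), THF, 65 °C; then H2O, rt
Reagents that add atoms: catecholborane (12), B1Oc2ccccc2O1; water, O
Why: Uncatalysed hydroboration of a terminal arylalkyne with catecholborane is a syn, anti-Markovnikov addition that places boron on the terminal carbon and sets the E geometry, and the catechol ester 13 hydrolyses readily in water to the boronic acid.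

Step 10
Reactants: 8 4,6-bis(benzyloxy)-2-hydroxy-3-methoxybenzaldehyde; 14 [(E)-2-[3-(benzyloxy)-4,5-dimethoxyphenyl]ethenyl]boronic acid (1.5 equiv)
Product: 17 5,7-bis(benzyloxy)-2-[3-(benzyloxy)-4,5-dimethoxyphenyl]-8-methoxy-2H-chromene (racemic), via Petasis aminophenol 15 (not isolated), via ortho-quinone methide 16 (not isolated)
Conditions: Bn2NH (40 mol %), 1,4-dioxane, 90 °C, Ar
Reagents that add atoms: none
Why: Dibenzylamine condenses with the aldehyde of 8 to an iminium ion, the neighbouring phenoxide coordinates the boron of 14, and the tetracoordinate boronate passes its styryl group intramolecularly to the iminium carbon, which forms C3–C4 with retention of the E geometry and gives aminophenol 15 (Petasis borono-Mannich reaction). At 90 °C the electron-rich ring A expels the amine from 15, which re-enters the cycle, and leaves ortho-quinone methide 16. Ring C then closes by a thermal disrotatory oxa-6π electrocyclization of the O=C8a–C4a=C4–C3=C2 oxatriene in its Z form, which makes O1–C2 and gives ring A its aromaticity back. The closest known reaction type is the secondary-amine-catalysed condensation of salicylaldehydes with alkenylboronic acids, styrylboronic acids included, to 2H-chromenes. C2 is the only new stereocentre and nothing controls it, so 17 should be racemic, which is harmless because C2 becomes sp2 in step 12. The step needs site selectivity in both the vinyl transfer and the closure, and this is secured because 8 carries one free hydroxyl only, ortho to the aldehyde and next to the future C8 methoxy, so that no other oxygen can bind boron or become O1.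

Step 11
Reactants: 17 5,7-bis(benzyloxy)-2-[3-(benzyloxy)-4,5-dimethoxyphenyl]-8-methoxy-2H-chromene
Product: 18 rac-(2S,3R,4R)-5,7-bis(benzyloxy)-2-[3-(benzyloxy)-4,5-dimethoxyphenyl]-8-methoxy-3,4-dihydro-2H-chromene-3,4-diol (2,3-trans-3,4-cis)
Conditions: OsO4 (cat.), NMO, acetone/H2O, rt
Reagents that add atoms: osmium tetroxide, O=[Os](=O)(=O)=O; N-methylmorpholine N-oxide, C[N+]1([O-])CCOCC1; water, O
Why: Upjohn dihydroxylation: the electron-rich styrene-type C3=C4 bond should undergo suprafacial addition of OsO4 on the face opposite the C2 aryl group, which sets C3 and C4 cis to each other and trans to the aryl group in racemic form.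

Step 12
Reactants: 18 rac-(2S,3R,4R)-flavan-3,4-diol
Product: 21 5,7-bis(benzyloxy)-2-[3-(benzyloxy)-4,5-dimethoxyphenyl]-3-hydroxy-8-methoxy-4H-chromen-4-one, via trans-dihydroflavonol 19 (not isolated), via chromane-3,4-dione 20 (not isolated)
Conditions: IBX (3 equiv), DMSO, rt
Reagents that add atoms: none
Why: IBX oxidises 1,2-diols to 1,2-diones without glycol cleavage, so that the benzylic C4 carbinol should go first to ketol 19, the C3 carbinol next to dione 20, and the doubly activated C2–H of 20 then shifts to oxygen to give the conjugated, hydrogen-bonded 3-hydroxychromen-4-one with loss of all stereocentres.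

Step 13
Reactants: 21 5,7-bis(benzyloxy)-2-[3-(benzyloxy)-4,5-dimethoxyphenyl]-3-hydroxy-8-methoxy-4H-chromen-4-one
Product: 22 3,5,7-trihydroxy-2-(3-hydroxy-4,5-dimethoxyphenyl)-8-methoxy-4H-chromen-4-one (CNP0225742.0)
Conditions: H2 (1 atm), 10% Pd/C, THF/MeOH, rt
Reagents that add atoms: none
Why: Catalytic hydrogenolysis cleaves the three aryl benzyl ethers under neutral conditions, while the methyl ethers and the vinylogous-ester C2=C3 bond of the chromenone are not reduced at ambient pressure.

**Compound list**

1 | 2,4,6-trihydroxybenzaldehyde | O=Cc1c(O)cc(O)cc1O | starting material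
2 | 2,4-bis(benzyloxy)-6-hydroxybenzaldehyde | O=Cc1c(O)cc(OCc2ccccc2)cc1OCc1ccccc1 | intermediate
3 | 2,4-bis(benzyloxy)-6-(methoxymethoxy)benzaldehyde | COCOc1cc(OCc2ccccc2)cc(OCc2ccccc2)c1C=O | intermediate
4 | 2,4-bis(benzyloxy)-6-(methoxymethoxy)phenyl formate | COCOc1cc(OCc2ccccc2)cc(OCc2ccccc2)c1OC=O | intermediate
5 | 2,4-bis(benzyloxy)-6-(methoxymethoxy)phenol | COCOc1cc(OCc2ccccc2)cc(OCc2ccccc2)c1O | intermediate
6 | 1,5-bis(benzyloxy)-2-methoxy-3-(methoxymethoxy)benzene | COCOc1cc(OCc2ccccc2)cc(OCc2ccccc2)c1OC | intermediate
7 | 3,5-bis(benzyloxy)-2-methoxyphenol | COc1c(O)cc(OCc2ccccc2)cc1OCc1ccccc1 | intermediate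
8 | 4,6-bis(benzyloxy)-2-hydroxy-3-methoxybenzaldehyde | COc1c(O)c(C=O)c(OCc2ccccc2)cc1OCc1ccccc1 | intermediate
9 | 3-hydroxy-4,5-dimethoxybenzaldehyde | COc1cc(C=O)cc(O)c1OC | starting material
10 | 3-(benzyloxy)-4,5-dimethoxybenzaldehyde | COc1cc(C=O)cc(OCc2ccccc2)c1OC | intermediate
11 | 1-(benzyloxy)-5-ethynyl-2,3-dimethoxybenzene | C#Cc1cc(OC)c(OC)c(OCc2ccccc2)c1 | intermediate
12 | catecholborane (1,3,2-benzodioxaborole) | B1Oc2ccccc2O1 | starting material
13 | 2-[(E)-2-[3-(benzyloxy)-4,5-dimethoxyphenyl]ethenyl]-1,3,2-benzodioxaborole | COc1cc(/C=C/B2Oc3ccccc3O2)cc(OCc2ccccc2)c1OC | intermediate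
14 | [(E)-2-[3-(benzyloxy)-4,5-dimethoxyphenyl]ethenyl]boronic acid | OB(O)/C=C/c1cc(OC)c(OC)c(OCc2ccccc2)c1 | intermediate
15 | 3,5-bis(benzyloxy)-2-[(E)-3-[3-(benzyloxy)-4,5-dimethoxyphenyl]-1-(dibenzylamino)prop-2-enyl]-6-methoxyphenol (racemic, one enantiomer drawn) | COc1c(O)c([C@H](/C=C/c2cc(OC)c(OC)c(OCc3ccccc3)c2)N(Cc2ccccc2)Cc2ccccc2)c(OCc2ccccc2)cc1OCc1ccccc1 | intermediate
16 | (6Z)-3,5-bis(benzyloxy)-6-[(E)-3-[3-(benzyloxy)-4,5-dimethoxyphenyl]prop-2-enylidene]-2-methoxycyclohexa-2,4-dien-1-one | O=C1C(OC)=C(OCc2ccccc2)C=C(OCc2ccccc2)/C1=C/C=C/c1cc(OC)c(OC)c(OCc2ccccc2)c1 | intermediate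
17 | 5,7-bis(benzyloxy)-2-[3-(benzyloxy)-4,5-dimethoxyphenyl]-8-methoxy-2H-chromene (racemic, one enantiomer drawn) | COc1cc([C@H]2C=Cc3c(OCc4ccccc4)cc(OCc4ccccc4)c(OC)c3O2)cc(OCc2ccccc2)c1OC | intermediate
18 | rac-(2S,3R,4R)-5,7-bis(benzyloxy)-2-[3-(benzyloxy)-4,5-dimethoxyphenyl]-8-methoxy-3,4-dihydro-2H-chromene-3,4-diol (2,3-trans-3,4-cis) | COc1cc([C@@H]2Oc3c(OC)c(OCc4ccccc4)cc(OCc4ccccc4)c3[C@@H](O)[C@H]2O)cc(OCc2ccccc2)c1OC | intermediate
19 | rac-(2S,3S)-5,7-bis(benzyloxy)-2-[3-(benzyloxy)-4,5-dimethoxyphenyl]-3-hydroxy-8-methoxy-2,3-dihydrochromen-4-one (2,3-trans) | COc1cc([C@@H]2Oc3c(OC)c(OCc4ccccc4)cc(OCc4ccccc4)c3C(=O)[C@H]2O)cc(OCc2ccccc2)c1OC | intermediate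
20 | 5,7-bis(benzyloxy)-2-[3-(benzyloxy)-4,5-dimethoxyphenyl]-8-methoxychromane-3,4-dione (racemic, one enantiomer drawn) | COc1cc([C@@H]2Oc3c(OC)c(OCc4ccccc4)cc(OCc4ccccc4)c3C(=O)C2=O)cc(OCc2ccccc2)c1OC | intermediate
21 | 5,7-bis(benzyloxy)-2-[3-(benzyloxy)-4,5-dimethoxyphenyl]-3-hydroxy-8-methoxy-4H-chromen-4-one | COc1cc(-c2oc3c(OC)c(OCc4ccccc4)cc(OCc4ccccc4)c3c(=O)c2O)cc(OCc2ccccc2)c1OC | intermediate
22 | 3,5,7-trihydroxy-2-(3-hydroxy-4,5-dimethoxyphenyl)-8-methoxy-4H-chromen-4-one | COc1cc(-c2oc3c(OC)c(O)cc(O)c3c(=O)c2O)cc(O)c1OC | target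

**Totals**
Total step count: 13.
Longest linear sequence: 10 steps (steps 1 to 6, then 10 to 13). The ring B branch has 3 steps (7 to 9).

**Steps most likely to fail**

Step 10.
- Risk: iminium formation may be sluggish at an aldehyde that is electron-rich and flanked on both sides. Compound 14 may protodeboronate during the long heating. The flavene may disproportionate under traces of acid or air during isolation.
- Fallback: it sets out from phenol 7 and aldehyde 10 and comes back at 17. A Wittig reaction of 10 with (triphenylphosphoranylidene)acetaldehyde in toluene at 80 °C should give (E)-3-[3-(benzyloxy)-4,5-dimethoxyphenyl]prop-2-enal F1. Heating 7, F1 and PhB(OH)2 with AcOH in toluene under Dean–Stark conditions should join the aldehyde carbon to the only free ortho carbon of 7 inside a boron template. This should give 5,7-bis(benzyloxy)-4-[(E)-2-[3-(benzyloxy)-4,5-dimethoxyphenyl]ethenyl]-8-methoxy-2-phenyl-4H-1,3,2-benzodioxaborinine F2. On continued heating it should fragment to the same ortho-quinone methide 16, which closes to 17. Here C4–C4a is made in place of C3–C4, while the O1–C2 electrocyclization stays as it is.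

Step 12.
- Risk: glycol cleavage of C3–C4 may compete. The very electron-rich benzylic C4 carbinol may ionise. The freshly formed enol may be over-oxidised by excess oxidant.
- Fallback: it sets out from diol 18 and comes back at 21, and it separates the two oxidations by mechanism. DDQ in dioxane at rt should abstract hydride only from the activated benzylic C4 position and stop at trans-dihydroflavonol 19, which is now isolated. I2 and KOAc in hot AcOH, a classical dehydrogenation of dihydroflavonols that acts on the enolised ketol and not on a carbinol, should then take 19 by way of 20 to 21. No compound outside the compound list is made on this detour (F0).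

Step 1.
- Risk: the alkylation may spread over mono-, bis- and tris-ethers, and the phloroglucinol nucleus may undergo C-benzylation.
- Fallback: it sets out from 1 and comes back at 2, and it replaces partial protection by full protection and directed deprotection. Excess BnBr and K2CO3 in DMF at 60 °C should give 2,4,6-tris(benzyloxy)benzaldehyde F3. MgBr2·OEt2 in toluene/Et2O at 80 °C should then chelate the aldehyde and cleave one of the two symmetry-equivalent ortho benzyl ethers. The resulting magnesium phenoxide chelate protects the second ortho ether, so the reaction should stop at 2.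

**Further compounds**

F1 | step 10 | (E)-3-[3-(benzyloxy)-4,5-dimethoxyphenyl]prop-2-enal | O=C/C=C/c1cc(OC)c(OC)c(OCc2ccccc2)c1
F2 | step 10 | 5,7-bis(benzyloxy)-4-[(E)-2-[3-(benzyloxy)-4,5-dimethoxyphenyl]ethenyl]-8-methoxy-2-phenyl-4H-1,3,2-benzodioxaborinine (racemic, one enantiomer drawn) | COc1c(OCc2ccccc2)cc(OCc2ccccc2)c2c1OB(c1ccccc1)O[C@H]2/C=C/c1cc(OC)c(OC)c(OCc2ccccc2)c1
F0 | step 12 | none | none
F3 | step 1 | 2,4,6-tris(benzyloxy)benzaldehyde | O=Cc1c(OCc2ccccc2)cc(OCc2ccccc2)cc1OCc1ccccc1
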